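The runs stem from a simulated flask with constants of no real substance, and the scatter is random.

Amounts first. The south-west flask at 25 °C had stood still from 96.0 h: complex with one exchanged read 40.8%, 40.7% and 39.1%, mean 40.2%, while starting complex stayed near 48.8%. That was 4.02 mM made from 10.5 mM of incoming ligand. With starting complex still on hand, I read the ligand as the limiting reagent, and 38.3% of it stood as complex with one exchanged. Taking [starting complex] as 7.44 mM on average, I got a rival concentration of 12.0 mM: the [starting complex] at which incoming ligand splits evenly between exchange and its losses. At this temperature and this amount of protic impurity, I took the share reaching the complex as [starting complex] / ([starting complex] + rival).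

the same everywhere: starting complex 10 mM; incoming ligand 10.5 mM
- south-west: protic impurity 10 mM; temperature 25 °C; the very flask that is asked about, followed so far
- north-west: protic impurity 15 mM; temperature 20 °C; run made earlier
- flask: protic impurity 10.0 mM; temperature 25 °C; time 8.0 d

- south-west (time / h: complex with one exchanged / %, starting complex / %): 12.0: 16.2, 59.4; 40.0: 34.3, 50.3; 72.0: 39.5, 49.1; 96.0: 40.8, 48.4; 144: 40.7, 47.1; 192: 39.1, 48.8
- north-west (time / h: complex with one exchanged / %, starting complex / %): 1.50: 2.0, 93.5; 3.00: 5.9, 89.4; 5.00: 9.2, 83.8; 8.00: 11.1, 76.7; 12.0: 14.9, 69.7; 20.0: 17.3, 61.8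

(each reading ± 1 percentage point)

- Thursday's: change nothing and wait 4.0 d more
- Wednesday's: at 8.0 d raise the temperature by 15 K, then wait 4.0 d
- Sunday's: at 8.0 d take out 90% of the complex with one exchanged then present, then wait 4.0 d
- Tuesday's: at 8.0 d add incoming ligand, 50.0% of the amount charged, then wait 4.0 d

- complex with one exchanged taken out counts as made
- candidate steps: starting complex + incoming ligand <-> leaving ligand + complex with one exchanged; complex with one exchanged + incoming ligand <-> leaving ligand + complex with two exchanged; complex with two exchanged + incoming ligand <-> leaving ligand + complex with three exchanged; complex with three exchanged + incoming ligand <-> leaving ligand + complex with four exchanged; incoming ligand -> decomposed reagent; protic impurity + incoming ligand -> quenched reagent; starting complex <-> dormant form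
- additions bring no volume worth counting

1. complex with one exchanged, in percent of the starting complex first charged, at 8.0 d
2. the option that brings most further complex with one exchanged ("none" if no option brings more than 2 percentage points) (Thursday's / Wednesday's / Sunday's / Tuesday's / none)
3. complex with one exchanged present, with what was taken out counted in, in percent of the starting complex first charged, after Wednesday's
4. complex with one exchanged present, with what was taken out counted in, in percent of the starting complex first charged, after Tuesday's

Note for the bench: expect 40.2% at 8.0 d, with the flask much as it stands. Waiting, heating and taking out product put no ligand in; added ligand does, so that was my choice. At the [starting complex] of 4.88 mM on the day of the addition, its share comes to 28.9%, so I reckoned that 5.25 mM brings 15 percentage points, about 55.2% in all.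

The forecast gave 40% (38.5% to 41.5%), Tuesday's, 38.5% (32% to 43%) and 54% (46% to 62%), the last lower than my figure: “Only added ligand helps.”

The flask gave 40.3%, then Tuesday's with 13 points against my 15 points, 38.6% after Wednesday's and 53.5% after Tuesday's. At 192 h, incoming ligand in the flask stood at 0.325% of its charge. Through my share, that remainder is worth 0.099 points, and Thursday's moved the product by −0.62 points.

    starting complex + incoming ligand ⇌ leaving ligand + complex with one exchanged (K = 48.0, k = 0.0640 L mol⁻¹ min⁻¹, Ea = 58.0 kJ mol⁻¹, ΔH = 12.0 kJ mol⁻¹)
    complex with one exchanged + incoming ligand ⇌ leaving ligand + complex with two exchanged (K = 0.360, k = 0.270 L mol⁻¹ min⁻¹, Ea = 73.0 kJ mol⁻¹, ΔH = −29.0 kJ mol⁻¹)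
    complex with two exchanged + incoming ligand ⇌ leaving ligand + complex with three exchanged (K = 1.90, k = 0.0230 L mol⁻¹ min⁻¹, Ea = 71.0 kJ mol⁻¹, ΔH = −81.0 kJ mol⁻¹)
    complex with three exchanged + incoming ligand ⇌ leaving ligand + complex with four exchanged (K = 50.0, k = 0.0730 L mol⁻¹ min⁻¹, Ea = 74.0 kJ mol⁻¹, ΔH = −66.0 kJ mol⁻¹)
    incoming ligand → decomposed reagent (k = 4.70 × 10⁻⁴ min⁻¹, Ea = 109 kJ mol⁻¹)
    protic impurity + incoming ligand → quenched reagent (k = 0.0130 L mol⁻¹ min⁻¹, Ea = 76.0 kJ mol⁻¹)
    starting complex ⇌ dormant form (K = 0.230, k = 6.10 × 10⁻⁴ min⁻¹, Ea = 106 kJ mol⁻¹, ΔH = 27.0 kJ mol⁻¹)
    (constants at 25 °C)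

In the neighbour flask with 42 mM of incoming ligand, at the same temperature and amount of protic impurity, the rival with [starting complex] taken at 5.00 mM gives a share of 29.4%, so I reckoned 12.3 mM of exchange, more than the 10 mM of complex charged. Computed, that neighbour flask held at 192 h 12.0 mM of leaving ligand, 70.7% of complex with one exchanged, 10.8% of complex with four exchanged, 13.2% of starting complex and 0.82% of its charged incoming ligand.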